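The catalyst charge is what you change from eta to alpha to epsilon, and you want to know what that does to the target at the end.

| setting | west | south-east | eta | alpha | epsilon |
|---|---|---|---|---|---|
| starting material | 13 mM | 40 mM | 20 mM | 20 mM | 20 mM |
| catalyst | 0.50 mM | 0.50 mM | 0.50 mM | 1.0 mM | 2.0 mM |
| remark | run made earlier | run made earlier |  |  |  |
| time |  |  | 2.5 d | 2.5 d | 2.5 d |

| west: time / h | west: target / % | south-east: time / h | south-east: target / % |
|---|---|---|---|
| 2.00 | 14.6 | 1.00 | 6.1 |
| 4.00 | 25.5 | 1.50 | 10.5 |
| 6.00 | 33.5 | 2.50 | 17.4 |
| 8.00 | 40.7 | 4.00 | 24.4 |
| 10.0 | 42.0 | 8.00 | 37.1 |
| 12.0 | 48.6 | 12.0 | 42.8 |

(scatter of a reading: 1 percentage point)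

- "hardly changes" means that all values lie within two and a half points (for a concentration: within two and a half percent of the largest)
- no earlier run changes the charge of catalyst; that part of a forecast is a guess

* amount of target at the end, in percent of the starting material charged for eta, alpha, epsilon, in this order
* the course of these numbers from the first flask to the last (falls, then rises / falls all the way / rises, then falls / rises all the way / hardly changes)

Follow one molecule of starting material. In the first instants it has a steady chance per hour of becoming target. The west run shows 14.6% at 2.00 h, and read as a first-order fall that is a half-life of 8.78 h. Call this the making clock, the half-life of starting material at 0.50 mM of catalyst, as read from the target that appears. The south-east run, at 40 mM instead of 13 mM, reads 9.06 h at 2.50 h, so the clock barely feels the charge of starting material; this is pseudo-first-order behaviour.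

Then comes the middle. By 12.0 h the clock gives 61.2% in the west run, but the reading is 48.6%, which is less. Either target is leaving or the making is slowing, and I can't tell which from these readings.

Now the end. Eta's 2.5 d is 6.83 clocks, so if the clock keeps running, 0.878% of the starting material stays in eta. My own reckoning takes the clock to shorten in step with the catalyst, which is a guess, since no run changes that charge. Then alpha and epsilon get through their starting material sooner than eta. So on this reckoning more catalyst has the 0.878% that eta keeps to add, far less than the 99.1% eta has already used. What target does after it is made is not in the clock, and I have no figure for that, but I commit to a row that hardly changes.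

The forecast says 64%, 84% and 95%, a course that rises all the way: “I favour deactivation or inhibition, shaded down: rises all the way.”

The flasks give 36.5%, 37.2% and 38.0% of target, so the course hardly changes.

    target ⇌ isomer of the product (K = 1.60, k = 0.0460 h⁻¹)
    starting material + target → side product (k = 0.700 M⁻¹ h⁻¹)
    starting material + catalyst → catalyst + target (k = 170 M⁻¹ h⁻¹)

In eta the making ran ahead of the loss of target to isomer of the product, with 6.59% of the starting material left at 1.25 d; at the end the flask holds 0.435%, beside the clock's 0.878%. While target stood there it turned into isomer of the product, a step whose relaxation half-life, both ways together, is 0.386 d, short against 2.5 d, and eta ended with 52.8% of that isomer. In epsilon the clock, taken as guessed at a quarter of its length, puts starting material under 2.00% of its charge at 0.516 d; the flask took 0.468 d.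

All runs are simulated for an exercise; the scatter is artificial.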